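(Readings and results stem from a simulated flask on assumed constants; noise was put on by code.)

The constant that can be read from these runs is the pseudo-first-order constant of J after a portion. J is added in portions, D is the initiator of its turning into G, and X is also present. The carried form is that constant divided by the charged c(D), called here the specific decay constant. In the ash run J falls from 13.9% at 0.667 min to 5.0% at 1.33 min, which reads as 1.54 /min. With c(D) = 58 mM, the specific decay constant reads 26.6 /M/min.

the same everywhere: J 2.3 M (in portions, 3)
- ash: X 0.097 M; D 58 mM; run made earlier; portions every 2.0 min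
- alder: X 0.15 M; D 58 mM; run made earlier; portions every 2.0 min
- larch: X 0.069 M; D 120 mM; run made earlier; portions every 2.0 min
- flask: X 0.0690 M; D 58 mM; the portions of J follow each other after 2.0 min, the first at the start; time 6.0 min

| run | time / min | G / % | J / % |
|---|---|---|---|
| ash | 0.667 | 17.8 | 13.9 |
| ash | 1.33 | 28.2 | 5.0 |
| ash | 2.00 | 30.7 | 2.4 |
| ash | 3.00 | 60.1 | 8.5 |
| ash | 4.00 | 65.5 | 1.6 |
| ash | 5.00 | 91.9 | 6.7 |
| alder | 0.667 | 19.4 | 13.3 |
| alder | 1.33 | 26.8 | 4.7 |
| alder | 2.00 | 32.5 | 2.9 |
| alder | 3.00 | 59.7 | 7.9 |
| alder | 4.00 | 65.1 | 1.0 |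
| alder | 5.00 | 91.3 | 8.7 |
| larch | 0.417 | 20.8 | 13.1 |
| larch | 0.667 | 27.0 | 5.3 |
| larch | 1.33 | 32.8 | 1.0 |
| larch | 2.50 | 59.0 | 5.0 |
| larch | 5.00 | 99.7 | 2.1 |

(each reading ± 1 percentage point)

- the numbers in the tables scatter by 1 percentage point (one standard deviation)

- amount of G in percent of the J charged, at 20 s, 1.5 min and 6.0 min

The alder run, with c(X) = 0.15 M against 0.097 M in ash, reads 1.57 /min, about the same as ash. These two readings therefore show no effect of X between those two values of c(X). The larch run, which differs from ash in c(X) as well, tests c(D): its last portion is 1.00 min old at 5.00 min, so the frozen constant leaves 1.37% of the charge as J from that portion, and the reading of J is 2.1%.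

The flask has the c(D) of ash and a lower c(X), 0.0690 M, the value of larch. Freezing the constant gives 1.54 /min, and each interval leaves 4.58% of the J present at its start. The ash run stops at 5.00 min with G at 91.9% and J at 6.7%, its last portion 1.00 min old. The flask is read with that portion 2.0 min old, so this reckoning puts its G higher than that ash reading. The first ash reading of J, run back along the frozen constant to the first portion, reads as a lag of 0.0998 min. This reckoning gives G of 10.1%, 29.5% and 98.4%.

The forecast gives 10%, 29.3% and 98%, and says “I expect no X effect in the flask”.

The flask gives 9.19%, 29.5% and 98.6%.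

    J + D → Q + G (k = 4.30 /M/min)
    J + Q → G + Q, rate k2*[Q]*[J] (k = 43.0 /M/min)
    Q + X → L (k = 0.0970 /M/min)
    D → Z (k = 1.30 /min)

In the flask the frozen half-life of J, 0.449 min, stands against 190 min for X by its capture of Q, and that capture makes no difference to G, with 98% of the charged X still unbound at 6.00 min. In the flask c(Q) stands at 0.0375 M at 3.00 min and 0.0368 M at 6.00 min, and the constant of J + Q times the first is 1.61 /min, while by 60.0 min c(Q) has sunk to 0.0266 M, with X at 83.1% of its charge.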